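The gamma run turns slow with 41.8% of its electrophile still unreacted at 25.0 h.

- gamma: electrophile 0.16 M; nucleophile 0.80 equiv; free base 0.50 equiv; protic impurity 0.016 M; run made earlier
- flask: electrophile 0.080 M; nucleophile 0.800 equiv; free base 0.500 equiv; protic impurity 0.0160 M; time 10 d

- gamma (time / h: electrophile / %, product / %): 1.50: 89.2, 11.9; 5.00: 69.8, 30.2; 8.00: 61.2, 39.7; 12.0: 52.5, 47.6; 20.0: 43.4, 56.6; 25.0: 41.8, 58.8

(scatter of a reading: 0.5 percentage points)

* part of the electrophile that has reacted at 10 d
* share of the unused nucleophile that is free and not bound as protonated nucleophile, at 10 d

- the earlier runs do not show how much of nucleophile is bound; that part of a forecast is a guess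
- no earlier run changes the charge of free base; that part of a forecast is a guess

Nucleophile stands at 0.80 equiv, less than one equivalent, so it is the limiting reagent. But the protic impurity may take nucleophile too. The reckoning here assumes the same rate constant for both takers. [Nucleophile] then cancels from the ratio of the two rates, which leaves [electrophile]/[protic impurity]. So both fall by the same fraction until the nucleophile is gone. For the flask that gives 66.7%: the sharing ceiling, the nucleophile charged divided by electrophile and protic impurity charged together. Time comes next. The electrophile charge times the time stands in the flask at 4.80 times its value at the last gamma reading. The reckoning therefore puts the flask a little under its ceiling. The free share of nucleophile stays unreckoned, as the earlier runs do not show how much of it is bound.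

The forecast gave 64% (60% to 72%) reacted and 3% (0.3% to 12%) free, holding that “Binding therefore looks nearly complete”.

The flask gives 65.4% reacted and 50.1% free.

    electrophile + nucleophile → acid set free + product (k = 0.0120 M⁻¹ min⁻¹)
    nucleophile + acid set free ⇌ protonated nucleophile, settled at all times (K = 450 M⁻¹)
    acid set free + free base ⇌ salt of the base, settled at all times (K = 1.20 × 10⁶ M⁻¹)
    acid set free → by-product carried off (k = 2.70 × 10⁻⁴ min⁻¹)
    nucleophile + protic impurity → quenched reagent (k = 0.0120 M⁻¹ min⁻¹)

In the flask, nucleophile goes to electrophile 5.0 times as fast as to protic impurity at 10.0 d, the same ratio as just after the start. Electrophile and protic impurity in the flask stand level at 35% and 35% of their charges, with nucleophile at 0.93%, and ten times as long brings the flask to 66.7% against the ceiling of 66.7%. For the neighbour flask with 0.020 M of electrophile the ceiling is 44.4%, and that flask gives 43.7%.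

The readings stem from a simulated flask with made-up constants; scatter was added.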